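Numbering (elemanolide): cyclohexane C5–C10; lactone C6–O–C12(=O)–C11(C13H3)–C7; vinyl C1=C2 and methyl C14 on C10; C4(=C3H2)–C15H2OH on C5; ester oxygen on C8; side chain C1′–C4′.
Cuts, in retrosynthetic order: C8–O ester (Mitsunobu, inversion); C1=C2 (lactol Wittig, which also frees C15–OH); C10–C14 (cyclopropanation and acid opening of a C1=C10 enol ether); C8–C9 (carbonyl-ene); C7–C8 and C11–C13 (conjugate addition and methylation of a butenolide); C5–C6 (allylboration).
Enabling feature: the two branches on C5, C3=C4–C15–O and C9=C10–C1–O, become identical when C1 and C15 share one oxygen, so C5 enters as the non-stereogenic C4 atom of a 3,5-dimethylideneoxane ring (O, C1, C10, C5, C4, C15).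
Forward order: oxane ring; allylboration of acrolein; acrylate ring-closing metathesis to the butenolide; dithiane addition and methylation; ene closure of the cyclohexane; angular methyl; opening of the oxane by Wittig reaction; esterification.
Stereochemistry: C6 from the (−)-Ipc2B reagent; C7 and C11 from anti additions to the butenolide; C5 and C8 in the ene step (chair, trans-lactone); C10 by 8β-OH-directed cyclopropanation; C8 corrected by Mitsunobu inversion; C3′ from the (S)-malic-acid-derived ester.
Key step: step 9

Step 1
Reactants: 1 2-bromoprop-2-en-1-ol; 2 2,3-dibromoprop-1-ene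
Product: 3 bis(2-bromoprop-2-en-1-yl) ether
Conditions: NaH, THF, 0 → 25 °C
Reagents that add atoms: none
Why: Williamson etherification, in which the alkoxide of 1 should displace the allylic bromide of 2 (SN2) while the vinylic bromides stay inert.

Step 2
Reactants: 3 bis(2-bromoprop-2-en-1-yl) ether; 4 ethyl formate
Product: 7 3,5-dimethylideneoxan-4-ol, via dilithio ether 5 (not isolated), via lithio enal 6 (not isolated)
Conditions: t-BuLi (4.1 equiv), Et2O, −78 °C; 4 (1.0 equiv, slow addition), −78 → 0 °C; aq. NH4Cl
Reagents that add atoms: none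
Why: Double bromine–lithium exchange followed by two additions to the one formate carbon (addition–elimination to 6, then six-membered-ring-forming 1,2-addition), the known route from di-organometallic reagents and formates to cyclic secondary alcohols; no stereocenter is formed.

Step 3
Reactants: 7 3,5-dimethylideneoxan-4-ol
Product: 8 3-(bromomethyl)-5-methylidene-5,6-dihydro-2H-pyran
Conditions: PBr3 (0.4 equiv), Et2O, −10 °C
Reagents that add atoms: phosphorus tribromide, BrP(Br)Br
Why: SN2′ bromination of a bis-allylic alcohol (as in divinylcarbinol to pentadienyl bromide) should give the rearranged primary bromide with a conjugated diene.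

Step 4
Reactants: 8 3-(bromomethyl)-5-methylidene-5,6-dihydro-2H-pyran; 9 acrolein
Product: 13 (1R)-1-(3,5-dimethylideneoxan-4-yl)prop-2-en-1-ol, via Grignard reagent 10 (not isolated), via allylborane 11 (not isolated), via borinate 12 (not isolated)
Conditions: Mg, Et2O, −15 °C; (−)-Ipc2BOMe, −78 → 25 °C; 9, −78 °C; NaOH, H2O2, 0 → 25 °C
Reagents that add atoms: none
Why: Asymmetric allylboration, in which the diisopinocampheylborane from (+)-α-pinene should add through a chair transition state by its γ-carbon (the future C5, not stereogenic because its two branches are identical) to the si face of acrolein, setting C6 as R.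

Step 5
Reactants: 13 (1R)-1-(3,5-dimethylideneoxan-4-yl)prop-2-en-1-ol; 14 acryloyl chloride
Product: 15 (1R)-1-(3,5-dimethylideneoxan-4-yl)prop-2-en-1-yl prop-2-enoate
Conditions: Et3N, DMAP (cat.), CH2Cl2, 0 °C
Reagents that add atoms: none
Why: Acylation of the secondary alcohol with an acid chloride under DMAP catalysis, which leaves C6 untouched.

Step 6
Reactants: 15 (1R)-1-(3,5-dimethylideneoxan-4-yl)prop-2-en-1-yl prop-2-enoate
Product: 16 (5R)-5-(3,5-dimethylideneoxan-4-yl)furan-2(5H)-one
Conditions: second-generation Grubbs catalyst RuCl2(=CHPh)(PCy3)(H2IMes) (5 mol %), CH2Cl2 (5 mM), 40 °C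
Reagents that add atoms: none
Why: Ring-closing metathesis, in which the ruthenium carbene should load on the monosubstituted vinyl group and close the five-membered butenolide onto the acrylate, the two 1,1-disubstituted methylidene groups being too hindered to compete.

Step 7
Reactants: 16 (5R)-5-(3,5-dimethylideneoxan-4-yl)furan-2(5H)-one; 17 1,3-dithiane
Product: 19 (3R,4R,5S)-5-(3,5-dimethylideneoxan-4-yl)-4-(1,3-dithian-2-yl)-3-methyloxolan-2-one, via lithium enolate 18 (not isolated)
Conditions: 17, n-BuLi, THF, −30 °C; HMPA, 16, −78 °C; MeI, −78 → −30 °C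
Reagents that add atoms: iodomethane, CI
Why: Tandem conjugate addition–enolate alkylation on a γ-substituted butenolide, in which 2-lithio-1,3-dithiane (a formyl anion equivalent, 1,4-addition favoured by HMPA) should add to C7 anti to the oxanyl group on C6 and the enolate should be methylated anti to the new C7 substituent, setting C7 and C11.

Step 8
Reactants: 19 (3R,4R,5S)-5-(3,5-dimethylideneoxan-4-yl)-4-(1,3-dithian-2-yl)-3-methyloxolan-2-one
Product: 20 (2S,3R,4R)-2-(3,5-dimethylideneoxan-4-yl)-4-methyl-5-oxooxolane-3-carbaldehyde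
Conditions: MeI, CaCO3, MeCN–H2O (4:1), 45 °C
Reagents that add atoms: water, O
Why: Alkylative hydrolysis of the dithioacetal (S-methylation, then hydrolysis buffered by CaCO3) should unmask the C8 aldehyde without touching the alkenes, and the trans arrangement at C7 is the stable one.

Step 9
Reactants: 20 (2S,3R,4R)-2-(3,5-dimethylideneoxan-4-yl)-4-methyl-5-oxooxolane-3-carbaldehyde
Product: 21 tricyclic enol ether, (5R,6S,7S,8S,11R)-8β-hydroxy-6α,12-olide with C1=C10 inside the oxane ring (O–C1H=C10–C5–C4(=C3H2)–C15H2) and 5αH
Conditions: Me2AlCl (2.5 equiv), CH2Cl2, −78 → −20 °C; aq. NaHCO3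
Reagents that add atoms: none
Why: Intramolecular Lewis-acid carbonyl-ene reaction of type 2: the Me2AlCl-bound C8 aldehyde is attacked by the terminal carbon C9 of one methylidene group while a hydrogen of the adjacent O–CH2 carbon (C1) passes to the carbonyl oxygen in a six-membered pericyclic array, so the double bond moves to C10=C1 and becomes a ring enol ether. The closest known reaction types are the Me2AlCl-promoted type 2 cyclization of 5-methyl-5-hexenals to 3-methylidenecyclohexanols and the ene reaction of allylic ethers, which gives enol ethers. One ring is closed, the cyclohexane C5–C10, in the 6-endo-trig mode with respect to C9=C10 (tether on the central ene carbon C10). C5 is set by the choice between the two diastereotopic methylidene groups: the trans-fused lactone holds O6 and C11 equatorial in the chair transition state, and the arm that does not react (C4) then prefers the equatorial position, giving 5αH; C8 is set by the pericyclic geometry, because only an axial (endo) carbonyl oxygen can reach the C1 hydrogen, giving the 8β-alcohol. The step needs group selectivity between the two methylidene carbons and ene rather than Prins behaviour; the first is secured by the rigid trans-lactone chair, the second by Me2AlCl, a proton scavenger and a Lewis acid weak enough to keep the process concerted at low temperature.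

Step 10
Reactants: 21 tricyclic enol ether
Product: 22 cyclopropyl ether, 21 with a CH2 group (C14) bridging C1 and C10 on the β-face (same side as 8β-OH)
Conditions: Et2Zn, CH2I2, CH2Cl2, −20 → 0 °C
Reagents that add atoms: diiodomethane, ICI
Why: Hydroxyl-directed Simmons–Smith cyclopropanation (Furukawa variant), in which the zinc alkoxide of the axial 8β-OH, 1,3-syn-axial to the β-face of C10, should deliver CH2 to the electron-rich enol ether from that face and so set C10, while the remote methylidene group reacts more slowly.

Step 11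
Reactants: 22 cyclopropyl ether
Product: 23 lactol, 10β-methyl compound with C1H(OH)–O–C15 (mixture at C1) and 8β-OH
Conditions: HCl (0.2 M), THF–H2O, 25 °C
Reagents that add atoms: water, O
Why: Acid opening of an alkoxycyclopropane (known from cyclopropanated glycals), in which protonation of the unsubstituted carbon C14 with cleavage of C1–C14, assisted by the ring oxygen, should give the angular methyl group and, after capture of the oxocarbenium ion by water, the lactol with C10 unchanged.

Step 12
Reactants: 23 lactol
Product: 24 (5S,6S,7S,8S,10R,11R)-8β,15-diol, the C8 epimer of the deacylated target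
Conditions: Ph3PCH3Br, KOtBu, THF, 0 → 40 °C
Reagents that add atoms: methyltriphenylphosphonium bromide, C[P+](c1ccccc1)(c1ccccc1)c1ccccc1.[Br-]
Why: Wittig methylenation of a lactol through its open hydroxy-aldehyde form should turn C1 into the vinyl group and set the C15 hydroxyl free in one operation.

Step 13
Reactants: 24 8β,15-diol
Product: 25 15-O-tert-butyldimethylsilyl ether of 24
Conditions: TBSCl (1.05 equiv), imidazole, CH2Cl2, 0 °C
Reagents that add atoms: tert-butyldimethylsilyl chloride, CC(C)(C)[Si](C)(C)Cl
Why: Selective silylation, in which the primary allylic C15 hydroxyl should react far faster than the hindered axial secondary 8β-OH.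

Step 14
Reactants: 26 methyl 2-[(4S)-2,2-dimethyl-1,3-dioxolan-4-yl]acetate
Product: 27 methyl 3-(dimethylamino)-2-[(4S)-2,2-dimethyl-1,3-dioxolan-4-yl]propanoate (mixture at C2)
Conditions: LiN(i-Pr)2, THF, −78 °C; CH2=NMe2+ I−, −78 → 0 °C
Reagents that add atoms: Eschenmoser's salt, C=[N+](C)C.[I-]
Why: Mannich reaction of the ester enolate at −78 °C, where the acetal β-oxygen is a poor leaving group; the new α-center disappears in the next step and the dioxolane stereocenter is not involved.

Step 15
Reactants: 27 methyl 3-(dimethylamino)-2-[(4S)-2,2-dimethyl-1,3-dioxolan-4-yl]propanoate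
Product: 30 2-[(4S)-2,2-dimethyl-1,3-dioxolan-4-yl]prop-2-enoic acid, via ammonium iodide 28 (not isolated), via methyl ester 29 (not isolated)
Conditions: MeI, MeOH, 25 °C; LiOH, THF–H2O, 0 → 25 °C; HCl to pH 3
Reagents that add atoms: lithium hydroxide, [Li+].[OH-]
Why: Quaternization, E1cB elimination of trimethylamine (α-methylenation) and saponification in one flask should give the acrylic acid with C3′ untouched.

Step 16
Reactants: 25 15-O-silyl 8β-alcohol; 30 2-[(4S)-2,2-dimethyl-1,3-dioxolan-4-yl]prop-2-enoic acid
Product: 31 protected target, 8α-ester with 3′,4′-O-isopropylidene and 15-O-TBS groups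
Conditions: PPh3, DIAD, toluene, 0 → 25 °C
Reagents that add atoms: none
Why: Mitsunobu esterification, in which the carboxylate should displace the activated axial 8β-oxyphosphonium group with inversion (SN2 from the open α-face, as with axial cyclohexanols), giving the equatorial 8α-ester and so correcting C8.

Step 17
Reactants: 31 protected target
Product: 32 CNP0260337.1
Conditions: AcOH–H2O (4:1), 40 °C
Reagents that add atoms: none
Why: Acid hydrolysis should remove the acetonide and the primary silyl ether together, leaving both esters and the alkenes intact.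

Compound list
1 | 2-bromoprop-2-en-1-ol | OCC(Br)=C | starting material
2 | 2,3-dibromoprop-1-ene | BrCC(Br)=C | starting material
3 | bis(2-bromoprop-2-en-1-yl) ether | C=C(Br)COCC(Br)=C | intermediate
4 | ethyl formate | CCOC=O | starting material
5 | bis(2-lithioprop-2-en-1-yl) ether | [Li]C(=C)COCC([Li])=C | intermediate
6 | 2-{[(2-lithioprop-2-en-1-yl)oxy]methyl}prop-2-enal | [Li]C(=C)COCC(=C)C=O | intermediate
7 | 3,5-dimethylideneoxan-4-ol | OC1C(=C)COCC1=C | intermediate
8 | 3-(bromomethyl)-5-methylidene-5,6-dihydro-2H-pyran | BrCC1=CC(=C)COC1 | intermediate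
9 | acrolein (prop-2-enal) | C=CC=O | starting material
10 | [(5-methylidene-5,6-dihydro-2H-pyran-3-yl)methyl]magnesium bromide | Br[Mg]CC1=CC(=C)COC1 | intermediate
11 | [(5-methylidene-5,6-dihydro-2H-pyran-3-yl)methyl]bis(isopinocampheyl)borane (Ipc from (+)-α-pinene) | C(B([C@@H]2C[C@@H]3C[C@H]([C@H]2C)C3(C)C)[C@@H]2C[C@@H]3C[C@H]([C@H]2C)C3(C)C)C1=CC(=C)COC1 | intermediate
12 | bis(isopinocampheyl)borinate of alcohol 13 | C=C[C@@H](OB([C@@H]2C[C@@H]3C[C@H]([C@H]2C)C3(C)C)[C@@H]2C[C@@H]3C[C@H]([C@H]2C)C3(C)C)C1C(=C)COCC1=C | intermediate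
13 | (1R)-1-(3,5-dimethylideneoxan-4-yl)prop-2-en-1-ol | C=C[C@@H](O)C1C(=C)COCC1=C | intermediate
14 | acryloyl chloride | C=CC(=O)Cl | starting material
15 | (1R)-1-(3,5-dimethylideneoxan-4-yl)prop-2-en-1-yl prop-2-enoate | C=C[C@@H](OC(=O)C=C)C1C(=C)COCC1=C | intermediate
16 | (5R)-5-(3,5-dimethylideneoxan-4-yl)furan-2(5H)-one | C1=CC(=O)O[C@H]1C2C(=C)COCC2=C | intermediate
17 | 1,3-dithiane | C1CSCSC1 | starting material
18 | lithium (4R,5S)-5-(3,5-dimethylideneoxan-4-yl)-4-(1,3-dithian-2-yl)-4,5-dihydrofuran-2-olate | S1CCCSC1[C@H]2[C@@H](OC(O[Li])=C2)C3C(=C)COCC3=C | intermediate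
19 | (3R,4R,5S)-5-(3,5-dimethylideneoxan-4-yl)-4-(1,3-dithian-2-yl)-3-methyloxolan-2-one | S1CCCSC1[C@H]2[C@@H](OC(=O)[C@@H]2C)C3C(=C)COCC3=C | intermediate
20 | (2S,3R,4R)-2-(3,5-dimethylideneoxan-4-yl)-4-methyl-5-oxooxolane-3-carbaldehyde | O=C[C@H]1[C@@H](OC(=O)[C@@H]1C)C2C(=C)COCC2=C | intermediate
21 | tricyclic enol ether: (5R,6S,7S,8S,11R)-8β-hydroxy-6α,12-olide (11α-methyl), cyclohexane C5–C10 fused to the ring O–C1H=C10–C5–C4(=C3H2)–C15H2, 5αH | C1=C2C[C@H](O)[C@H]3[C@@H](OC(=O)[C@@H]3C)[C@@H]2C(=C)CO1 | intermediate
22 | cyclopropyl ether: 21 with C14H2 bridging C1 and C10 on the β-face (cis to 8β-OH) | C1[C@H]2OCC(=C)[C@H]3[C@H](OC(=O)[C@@H]4C)[C@@H]4[C@@H](O)C[C@]123 | intermediate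
23 | lactol: 10β-methyl, C1H(OH)–O–C15 ring (both C1 epimers), 8β-OH, 6α,12-olide | OC1OCC(=C)[C@H]2[C@H](OC(=O)[C@@H]3C)[C@@H]3[C@@H](O)C[C@]12C | intermediate
24 | (5S,6S,7S,8S,10R,11R)-8β,15-dihydroxy-11βH,13-dihydroelema-1,3-dien-6α,12-olide (C8 epimer of the deacylated target) | C=C[C@@]1(C)C[C@H](O)[C@H]2[C@@H](OC(=O)[C@@H]2C)[C@@H]1C(=C)CO | intermediate
25 | 15-O-tert-butyldimethylsilyl ether of 24 | C=C[C@@]1(C)C[C@H](O)[C@H]2[C@@H](OC(=O)[C@@H]2C)[C@@H]1C(=C)CO[Si](C)(C)C(C)(C)C | intermediate
26 | methyl 2-[(4S)-2,2-dimethyl-1,3-dioxolan-4-yl]acetate | COC(=O)C[C@H]1COC(C)(C)O1 | starting material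
27 | methyl 3-(dimethylamino)-2-[(4S)-2,2-dimethyl-1,3-dioxolan-4-yl]propanoate | COC(=O)C(CN(C)C)[C@H]1COC(C)(C)O1 | intermediate
28 | {2-[(4S)-2,2-dimethyl-1,3-dioxolan-4-yl]-3-methoxy-3-oxopropyl}trimethylammonium iodide | COC(=O)C(C[N+](C)(C)C)[C@H]1COC(C)(C)O1.[I-] | intermediate
29 | methyl 2-[(4S)-2,2-dimethyl-1,3-dioxolan-4-yl]prop-2-enoate | COC(=O)C(=C)[C@H]1COC(C)(C)O1 | intermediate
30 | 2-[(4S)-2,2-dimethyl-1,3-dioxolan-4-yl]prop-2-enoic acid | OC(=O)C(=C)[C@H]1COC(C)(C)O1 | intermediate
31 | protected target: 8α-O-{2-[(4S)-2,2-dimethyl-1,3-dioxolan-4-yl]prop-2-enoyl}, 15-O-TBS | C=C[C@@]1(C)C[C@@H](OC(=O)C(=C)[C@H]2COC(C)(C)O2)[C@H]3[C@@H](OC(=O)[C@@H]3C)[C@@H]1C(=C)CO[Si](C)(C)C(C)(C)C | intermediate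
32 | CNP0260337.1, (5S,6S,7S,8R,10R,11R)-8α-O-[(3S)-3,4-dihydroxy-2-methylidenebutanoyl]-15-hydroxy-11βH,13-dihydroelema-1,3-dien-6α,12-olide | C=C[C@@]1(C)C[C@@H](OC(=O)C(=C)[C@H](O)CO)[C@H]2[C@@H](OC(=O)[C@@H]2C)[C@@H]1C(=C)CO | target

Total step count: 17. Longest linear sequence: 15 steps (steps 1–13, 16 and 17); steps 14 and 15 make the side-chain acid.

Steps most likely to fail

Step 9. The cyclization may be diverted into stepwise cationic Prins chemistry (chloride capture or hydride shift at C10), and the two methylidene groups may not be told apart well enough. The fallback sets out from 20 and closes the same bond as a chloro-Prins cyclization with MeAlCl2 (CH2Cl2, −78 °C), chloride being passed from the aluminium alkoxide to C10 on the face of the oxygen. This should give the syn-1,3-chlorohydrin, the 10β-chloro-8β-hydroxy tricyclic lactone F1. Dehydrochlorination towards the oxygen-bearing C1 (DBU, toluene, 80 °C) then gives the enol ether, and the route is rejoined at 21.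

Step 12. The lactone may migrate to the free 8β-hydroxyl (base-induced translactonization to the cis-fused 8,12-lactone) while the ylide and the C15 alkoxide are present. The fallback sets out from 23 and replaces the basic phosphorus ylide by the non-basic methylene reagent made from CH2Br2, Zn and TiCl4 (THF–CH2Cl2, 0 °C). This reagent methylenates hindered aldehydes beside lactones and free hydroxyl groups, so it should give the diol directly; the route is rejoined at 24 with no new compound (F0).

Step 16. Elimination towards C7 or C9 may outrun substitution at the hindered axial alcohol. The fallback sets out from 25 and sets C8 by a redox pair followed by an esterification with retention: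
- Oxidation with Dess–Martin periodinane (CH2Cl2, 25 °C) gives the 8-ketone F2.
- Electron-transfer reduction (SmI2, i-PrOH, THF, 0 °C) should give the more stable equatorial alcohol, the 8α-hydroxy 15-O-silyl ether F3; the 1,3-diaxial methyl group on C10 strongly disfavours the axial alcohol.
- Yamaguchi esterification with 30 (2,4,6-trichlorobenzoyl chloride, Et3N, DMAP, toluene) rejoins the route at 31.

Further compounds
F1 | step 9 | 10β-chloro-8β-hydroxy tricyclic lactone (formal HCl adduct of 21 across C10=C1, chlorine on C10) | C1OCC(=C)[C@H]2[C@H](OC(=O)[C@@H]3C)[C@@H]3[C@@H](O)C[C@]12Cl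
F0 | step 12 | none | none
F2 | step 16 | 8-ketone of 25 (15-O-TBS) | C=C[C@@]1(C)CC(=O)[C@H]2[C@@H](OC(=O)[C@@H]2C)[C@@H]1C(=C)CO[Si](C)(C)C(C)(C)C
F3 | step 16 | 8α-hydroxy 15-O-TBS ether (C8 epimer of 25) | C=C[C@@]1(C)C[C@@H](O)[C@H]2[C@@H](OC(=O)[C@@H]2C)[C@@H]1C(=C)CO[Si](C)(C)C(C)(C)C
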